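**Plan**

1. Retrosynthesis: the O–CH3 bond of a 6-O-methyl ether is cut last; then the dihydropyran ring (ring B) is opened at C3–C4 and at O1–C8a together. This gives oxirane 16 (O1, C2, C3 and the whole side chain) and ortho-bromobenzyl chloride 20 (C4, C4a and C8a of the benzene ring, ring A).
2. Enabling feature: ring B is an O1–C2–C3 triad (the atoms of a 2,2-disubstituted oxirane) joined to a benzylic carbon C4 whose ring carbon C4a is ortho to C8a. C2 is quaternary and no bond to it is made or broken, its alkoxide has no β-hydrogen, and ring A is fully substituted, so the benzylic nucleophile can only react through C4.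
3. Oxirane 16 is cut at C1′–C2′ (2-methylglycidyl tosylate 13 plus C15 bromide 11); the chain is cut at C4′–C5′ (β-lactone opening) and at C10′–C11′ (methallyl coupling).
4. Forward: chain (steps 1–6), oxirane (steps 7–8), ring A fragment (steps 9–11), annulation of ring B onto ring A (step 12), release of the phenol (step 13).
5. Stereochemistry: C2 from (S)-2-methylglycidol (a Sharpless-epoxidation chiral-pool reagent, all four bonds kept); C4′ from (R)-β-butyrolactone by SN2 inversion; C8′ from (S)-citronellyl bromide. None is touched afterwards.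

Key step: step 12

Remark: chain atoms are numbered C1′ to C13′ from C2 of the chroman. Because of the C12′ alkene the CIP descriptor at C8′ is S, although the spatial arrangement is that of the natural tocopherol side chain. Compounds 1, 4, 7, 12 and 17 are taken as commercially available.

**Route**

Step 1
Reactants: 1 (S)-citronellyl bromide, (6S)-8-bromo-2,6-dimethyloct-2-ene
Product: 3 (4S)-6-bromo-4-methylhexan-1-ol, via ozonide 2 (not isolated)
Conditions: O3, CH2Cl2, −78 °C; then NaBH4, MeOH, −78 °C to rt
Reagents that add atoms: ozone, [O-][O+]=O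
Why: Ozonolysis cleaves only the trisubstituted alkene and hydride reduction of ozonide 2 in the same flask gives the primary alcohol, while the primary bromide and the stereocenter taken from 1 are not touched.

Step 2
Reactants: 3 (4S)-6-bromo-4-methylhexan-1-ol; 4 methallylmagnesium chloride
Product: 5 (4R)-4,8-dimethylnon-8-en-1-ol
Conditions: 4 (2.5 equiv), Li2CuCl4 (3 mol%), THF, −20 °C to rt; then aq. HCl
Reagents that add atoms: none
Why: Copper-catalysed alkyl–alkyl Grignard cross-coupling at the primary bromide with the symmetrical methallyl nucleophile (one equivalent of 4 is spent on the hydroxyl) puts on the isopropenyl end; the stereocenter is not involved and its descriptor changes from S to R only through the change of ligand priorities.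

Step 3
Reactants: 5 (4R)-4,8-dimethylnon-8-en-1-ol
Product: 6 (6R)-9-bromo-2,6-dimethylnon-1-ene
Conditions: CBr4, PPh3, CH2Cl2, 0 °C
Reagents that add atoms: carbon tetrabromide, BrC(Br)(Br)Br
Why: The Appel reaction converts the primary alcohol into the bromide under neutral conditions that leave the 1,1-disubstituted alkene and the stereocenter alone.

Step 4
Reactants: 6 (6R)-9-bromo-2,6-dimethylnon-1-ene; 7 (R)-β-butyrolactone, (4R)-4-methyloxetan-2-one
Product: 9 (3R,7S)-3,7,11-trimethyldodec-11-enoic acid, via alkylmagnesium bromide 8 (not isolated)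
Conditions: Mg, THF, rt; then 7, CuBr·SMe2 (5 mol%), THF/Me2S, −30 to 0 °C; then aq. HCl
Reagents that add atoms: none
Why: Copper-catalysed SN2 opening of the β-lactone at its methyl-bearing carbon (alkyl–oxygen cleavage) by primary Grignard reagent 8 gives the 3-methyl acid, and C3 of 9 (C4′ of the target) is set by inversion of the (R) lactone stereocenter.

Step 5
Reactants: 9 (3R,7S)-3,7,11-trimethyldodec-11-enoic acid
Product: 10 (3R,7S)-3,7,11-trimethyldodec-11-en-1-ol
Conditions: LiAlH4, THF, 0 °C to rt; then H2O
Reagents that add atoms: none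
Why: LiAlH4 reduction takes the carboxylic acid to the primary alcohol, and the isolated alkene and both stereocenters are inert to hydride.

Step 6
Reactants: 10 (3R,7S)-3,7,11-trimethyldodec-11-en-1-ol
Product: 11 (6S,10R)-12-bromo-2,6,10-trimethyldodec-1-ene
Conditions: CBr4, PPh3, CH2Cl2, 0 °C
Reagents that add atoms: carbon tetrabromide, BrC(Br)(Br)Br
Why: The Appel reaction as in step 3 gives the primary bromide needed for the Grignard reagent of step 8 without touching the alkene or the stereocenters.

Step 7
Reactants: 12 (S)-2-methylglycidol, [(2S)-2-methyloxiran-2-yl]methanol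
Product: 13 [(2R)-2-methyloxiran-2-yl]methyl 4-methylbenzenesulfonate
Conditions: TsCl, Et3N, DMAP (cat.), CH2Cl2, 0 °C
Reagents that add atoms: 4-toluenesulfonyl chloride, Cc1ccc(cc1)S(Cl)(=O)=O
Why: Sulfonylation of the primary hydroxyl makes the leaving group for the epoxide relay of step 8; no bond at the quaternary stereocenter changes, and the descriptor goes from S to R only by priority.

Step 8
Reactants: 11 (6S,10R)-12-bromo-2,6,10-trimethyldodec-1-ene; 13 [(2R)-2-methyloxiran-2-yl]methyl 4-methylbenzenesulfonate
Product: 16 (2R)-2-methyl-2-[(4R,8S)-4,8,12-trimethyltridec-12-en-1-yl]oxirane, via alkylmagnesium bromide 14 (not isolated), via hydroxy tosylate 15 (not isolated)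
Conditions: Mg, THF, rt; then 13, CuI (10 mol%), THF, −40 to 0 °C; then NaOMe, MeOH, 0 °C to rt
Reagents that add atoms: none
Why: Copper-catalysed Grignard opening of the oxirane of 13 at its CH2 (the neopentyl-type CH2OTs is displaced far more slowly) and then base-induced 3-exo-tet Williamson closure of the tertiary alkoxide of 15 onto CH2OTs move the epoxide to the other side, and because the quaternary carbon keeps all four bonds (R)-13 gives (2R)-16.

Step 9
Reactants: 17 2,3,6-trimethylphenol
Product: 18 4-bromo-2,3,6-trimethylphenol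
Conditions: NBS, MeCN, 0 °C
Reagents that add atoms: N-bromosuccinimide, BrN1C(=O)CCC1=O
Why: Electrophilic aromatic bromination goes para to the hydroxyl because both ortho positions carry methyl groups.

Step 10
Reactants: 18 4-bromo-2,3,6-trimethylphenol
Product: 19 1-bromo-4-methoxy-2,3,5-trimethylbenzene
Conditions: MeI, K2CO3, acetone, reflux
Reagents that add atoms: iodomethane, CI
Why: Williamson O-methylation of the phenoxide gives a methyl ether that survives the acid of step 11 and the organometallic and basic conditions of step 12.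

Step 11
Reactants: 19 1-bromo-4-methoxy-2,3,5-trimethylbenzene
Product: 20 1-bromo-2-(chloromethyl)-4-methoxy-3,5,6-trimethylbenzene
Conditions: (CH2O)n, HCl (gas), ZnCl2 (cat.), AcOH, 70 °C
Reagents that add atoms: formaldehyde (as paraformaldehyde), C=O; hydrogen chloride, Cl
Why: Blanc chloromethylation can only take place at the single free ring position, which is ortho and para to two methyl groups and next to the bromine, and this places the CH2Cl group ortho to C–Br as step 12 requires.

Step 12
Reactants: 20 1-bromo-2-(chloromethyl)-4-methoxy-3,5,6-trimethylbenzene; 16 (2R)-2-methyl-2-[(4R,8S)-4,8,12-trimethyltridec-12-en-1-yl]oxirane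
Product: 23 (2R)-6-methoxy-2,5,7,8-tetramethyl-2-[(4R,8S)-4,8,12-trimethyltridec-12-en-1-yl]-3,4-dihydro-2H-chromene, via benzylmagnesium chloride 21 (not isolated), via bromo alcohol 22 (not isolated)
Conditions: 20, Mg, THF, 0 °C; then 16, CuI (10 mol%), THF, −30 to 0 °C; then t-BuOH (quench of excess 21), NaOt-Bu, Pd2(dba)3 (2.5 mol%), 2-(di-tert-butylphosphino)-1,1′-binaphthyl (6 mol%), toluene, 80 °C, same flask
Reagents that add atoms: none
Why: Magnesium inserts into the benzylic C–Cl bond of 20 (the hindered aryl C–Br bond is kept), and copper-mediated SN2 attack of the benzylic carbon C4 of 21 on the unsubstituted oxirane carbon of 16 forms C3–C4 and sets free the tertiary C2 alkoxide 22; after base and catalyst are added, zerovalent palladium inserts into the C8a–Br bond ortho to the new chain, the alkoxide displaces bromide on palladium and C–O reductive elimination forms O1–C8a. The closest known reaction types are the copper-catalysed opening of 2,2-disubstituted epoxides by benzylic Grignard reagents and the palladium-catalysed intramolecular etherification of tertiary alcohols with aryl bromides (Buchwald–Hartwig type), here run one after the other in one flask as a formal [3+3] annulation. Ring B closes in the second event by reductive elimination from a seven-membered aryl(alkoxo)palladium chelate, formally a 6-exo attack of O1 on the ipso carbon C8a. No stereocenter is created: C2 comes from 16 with retention because neither new bond ends at C2 and none of its four bonds is broken, and C4′ and C8′ are remote. The step needs attack at the oxirane CH2 and not at the quaternary carbon (secured by the steric bias of SN2 under copper catalysis at low temperature, which should also outrun magnesium-halide-induced epoxide rearrangement), reaction through C4 and not through the ring (both ortho positions of 21 are substituted), and O-arylation in preference to reduction of the aryl bromide (the tertiary alkoxide has no hydrogen on its carbinol carbon, so β-hydride elimination is impossible).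

Step 13
Reactants: 23 (2R)-6-methoxy-2,5,7,8-tetramethyl-2-[(4R,8S)-4,8,12-trimethyltridec-12-en-1-yl]-3,4-dihydro-2H-chromene
Product: 24 (2R)-2,5,7,8-tetramethyl-2-[(4R,8S)-4,8,12-trimethyltridec-12-en-1-yl]-3,4-dihydro-2H-chromen-6-ol
Conditions: NaSEt, DMF, 130 °C, argon; then aq. HCl
Reagents that add atoms: none
Why: Ethanethiolate removes the O-methyl group by SN2 attack at the methyl carbon, while the tertiary alkyl aryl ether of ring B, the terminal alkene and the three stereocenters are inert to this soft nucleophile.

**Compound list**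

1 | (S)-citronellyl bromide, (6S)-8-bromo-2,6-dimethyloct-2-ene | BrCC[C@@H](C)CCC=C(C)C | starting material
2 | 3-[(3S)-5-bromo-3-methylpentyl]-5,5-dimethyl-1,2,4-trioxolane (ozonide, both epimers at the ring CH) | BrCC[C@@H](C)CCC1OOC(C)(C)O1 | intermediate
3 | (4S)-6-bromo-4-methylhexan-1-ol | BrCC[C@@H](C)CCCO | intermediate
4 | methallylmagnesium chloride, (2-methylprop-2-en-1-yl)magnesium chloride | C=C(C)C[Mg]Cl | starting material
5 | (4R)-4,8-dimethylnon-8-en-1-ol | C=C(C)CCC[C@@H](C)CCCO | intermediate
6 | (6R)-9-bromo-2,6-dimethylnon-1-ene | C=C(C)CCC[C@@H](C)CCCBr | intermediate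
7 | (R)-β-butyrolactone, (4R)-4-methyloxetan-2-one | C[C@@H]1CC(=O)O1 | starting material
8 | [(4R)-4,8-dimethylnon-8-en-1-yl]magnesium bromide | C=C(C)CCC[C@@H](C)CCC[Mg]Br | intermediate
9 | (3R,7S)-3,7,11-trimethyldodec-11-enoic acid | C=C(C)CCC[C@@H](C)CCC[C@@H](C)CC(=O)O | intermediate
10 | (3R,7S)-3,7,11-trimethyldodec-11-en-1-ol | C=C(C)CCC[C@@H](C)CCC[C@@H](C)CCO | intermediate
11 | (6S,10R)-12-bromo-2,6,10-trimethyldodec-1-ene | C=C(C)CCC[C@@H](C)CCC[C@@H](C)CCBr | intermediate
12 | (S)-2-methylglycidol, [(2S)-2-methyloxiran-2-yl]methanol | C[C@]1(CO)CO1 | starting material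
13 | [(2R)-2-methyloxiran-2-yl]methyl 4-methylbenzenesulfonate | C[C@]1(COS(=O)(=O)c2ccc(C)cc2)CO1 | intermediate
14 | [(3R,7S)-3,7,11-trimethyldodec-11-en-1-yl]magnesium bromide | C=C(C)CCC[C@@H](C)CCC[C@@H](C)CC[Mg]Br | intermediate
15 | (2R,6R,10S)-2-hydroxy-2,6,10,14-tetramethylpentadec-14-en-1-yl 4-methylbenzenesulfonate (bromomagnesium alkoxide in the flask) | C=C(C)CCC[C@@H](C)CCC[C@@H](C)CCC[C@@](C)(O)COS(=O)(=O)c1ccc(C)cc1 | intermediate
16 | (2R)-2-methyl-2-[(4R,8S)-4,8,12-trimethyltridec-12-en-1-yl]oxirane | C=C(C)CCC[C@@H](C)CCC[C@@H](C)CCC[C@]1(C)CO1 | intermediate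
17 | 2,3,6-trimethylphenol | Cc1ccc(C)c(O)c1C | starting material
18 | 4-bromo-2,3,6-trimethylphenol | Cc1cc(Br)c(C)c(C)c1O | intermediate
19 | 1-bromo-4-methoxy-2,3,5-trimethylbenzene | COc1c(C)cc(Br)c(C)c1C | intermediate
20 | 1-bromo-2-(chloromethyl)-4-methoxy-3,5,6-trimethylbenzene | COc1c(C)c(CCl)c(Br)c(C)c1C | intermediate
21 | [(2-bromo-5-methoxy-3,4,6-trimethylphenyl)methyl]magnesium chloride | COc1c(C)c(C[Mg]Cl)c(Br)c(C)c1C | intermediate
22 | (3R,7R,11S)-1-(2-bromo-5-methoxy-3,4,6-trimethylphenyl)-3,7,11,15-tetramethylhexadec-15-en-3-ol (chloromagnesium alkoxide in the flask) | C=C(C)CCC[C@@H](C)CCC[C@@H](C)CCC[C@@](C)(O)CCc1c(C)c(OC)c(C)c(C)c1Br | intermediate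
23 | (2R)-6-methoxy-2,5,7,8-tetramethyl-2-[(4R,8S)-4,8,12-trimethyltridec-12-en-1-yl]-3,4-dihydro-2H-chromene | C=C(C)CCC[C@@H](C)CCC[C@@H](C)CCC[C@]1(C)CCc2c(C)c(OC)c(C)c(C)c2O1 | intermediate
24 | (2R)-2,5,7,8-tetramethyl-2-[(4R,8S)-4,8,12-trimethyltridec-12-en-1-yl]-3,4-dihydro-2H-chromen-6-ol (CNP0115007.1) | C=C(C)CCC[C@@H](C)CCC[C@@H](C)CCC[C@]1(C)CCc2c(C)c(O)c(C)c(C)c2O1 | target

**Step count and risks**

Total step count: 13. Longest linear sequence: 9 steps (steps 1–6, 8, 12, 13).

Step 12. The benzylic Grignard reagent may homocouple as it forms, the oxirane may rearrange under magnesium halide before it is benzylated, or the palladium cycle may stall in the magnesium- and copper-laden one-pot mixture. The fallback sets out from 16 and comes back at 24 (step 13 is then not needed); it closes ring B at the quinone oxidation level instead of by cross-coupling. Blanc chloromethylation of commercial 1,4-dimethoxy-2,3,5-trimethylbenzene gives 2-(chloromethyl)-1,4-dimethoxy-3,5,6-trimethylbenzene F1. Its Grignard reagent, (2,5-dimethoxy-3,4,6-trimethylbenzyl)magnesium chloride F2, opens 16 (CuI cat., THF, −30 °C) to the tertiary alcohol (3R,7R,11S)-1-(2,5-dimethoxy-3,4,6-trimethylphenyl)-3,7,11,15-tetramethylhexadec-15-en-3-ol F3. Oxidative demethylation with (NH4)2Ce(NO3)6 in aqueous MeCN should give the hydroxy quinone 2-[(3R,7R,11S)-3-hydroxy-3,7,11,15-tetramethylhexadec-15-en-1-yl]-3,5,6-trimethylcyclohexa-2,5-diene-1,4-dione F4. Na2S2O4 reduces it to the hydroquinone 2-[(3R,7R,11S)-3-hydroxy-3,7,11,15-tetramethylhexadec-15-en-1-yl]-3,5,6-trimethylbenzene-1,4-diol F5, and mild acid (cat. p-TsOH, toluene, 60 °C, argon) should close it to 24. In this known type of tocopherol ring closure the tertiary hydroxyl replaces the ring oxygen at C8a through the hemiketal of the keto form, so C2 should be retained.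

Step 11. Electrophilic substitution at the only free position, which is flanked by bromine and a methyl group, may be too slow, and the benzyl chloride formed may alkylate a second arene molecule or the ether may be cleaved by the acid. The fallback sets out from 19 and comes back at 20; it introduces the carbon at the aldehyde level with a stronger, irreversible electrophile. Rieche formylation (Cl2CHOMe, TiCl4, CH2Cl2, 0 °C) should give 2-bromo-5-methoxy-3,4,6-trimethylbenzaldehyde F6, NaBH4 in MeOH gives (2-bromo-5-methoxy-3,4,6-trimethylphenyl)methanol F7, and conc. HCl converts this electron-rich benzylic alcohol into 20.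

Step 8. Direct displacement of the tosylate by the Grignard reagent, in competition with oxirane opening, would lead to the epimeric epoxide and so erode the configuration at C2; the alkoxide closure may also be incomplete. The fallback sets out from 12 and 14 and comes back at 15; it forms the C–C bond with no leaving group in the molecule. (S)-2-Methylglycidol 12 is first converted into its magnesium alkoxide with i-PrMgCl and then opened at the oxirane CH2 by 14 (CuI cat., THF, −30 °C) to give (2R,6R,10S)-2,6,10,14-tetramethylpentadec-14-ene-1,2-diol F8. Selective tosylation of the primary hydroxyl (TsCl, pyridine, 0 °C) gives 15, which is closed to 16 with NaOMe as in step 8.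

**Further compounds**

F1 | step 12 | 2-(chloromethyl)-1,4-dimethoxy-3,5,6-trimethylbenzene | COc1c(C)c(C)c(OC)c(CCl)c1C
F2 | step 12 | (2,5-dimethoxy-3,4,6-trimethylbenzyl)magnesium chloride | COc1c(C)c(C)c(OC)c(C[Mg]Cl)c1C
F3 | step 12 | (3R,7R,11S)-1-(2,5-dimethoxy-3,4,6-trimethylphenyl)-3,7,11,15-tetramethylhexadec-15-en-3-ol | C=C(C)CCC[C@@H](C)CCC[C@@H](C)CCC[C@@](C)(O)CCc1c(C)c(OC)c(C)c(C)c1OC
F4 | step 12 | 2-[(3R,7R,11S)-3-hydroxy-3,7,11,15-tetramethylhexadec-15-en-1-yl]-3,5,6-trimethylcyclohexa-2,5-diene-1,4-dione | C=C(C)CCC[C@@H](C)CCC[C@@H](C)CCC[C@@](C)(O)CCC1=C(C)C(=O)C(C)=C(C)C1=O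
F5 | step 12 | 2-[(3R,7R,11S)-3-hydroxy-3,7,11,15-tetramethylhexadec-15-en-1-yl]-3,5,6-trimethylbenzene-1,4-diol | C=C(C)CCC[C@@H](C)CCC[C@@H](C)CCC[C@@](C)(O)CCc1c(C)c(O)c(C)c(C)c1O
F6 | step 11 | 2-bromo-5-methoxy-3,4,6-trimethylbenzaldehyde | COc1c(C)c(C=O)c(Br)c(C)c1C
F7 | step 11 | (2-bromo-5-methoxy-3,4,6-trimethylphenyl)methanol | COc1c(C)c(CO)c(Br)c(C)c1C
F8 | step 8 | (2R,6R,10S)-2,6,10,14-tetramethylpentadec-14-ene-1,2-diol | C=C(C)CCC[C@@H](C)CCC[C@@H](C)CCC[C@@](C)(O)CO
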